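A flat line of readings is easily taken for an equilibrium, yet a flask also goes flat when a charge has been consumed, and the two cases call for different actions. The flask asked about follows the eta recipe; alpha is the earlier run, with less partner and a lower temperature.

the same everywhere: solid substrate 0.80 M
- eta: partner 1.44 M; temperature 20 °C; the very flask that is asked about, followed so far
- alpha: partner 0.72 M; temperature 15 °C; run made earlier
- flask: partner 1.44 M; temperature 20 °C; time 2.5 d

eta run (percent of the solid substrate charged)

| time / h | target / % |
|---|---|
| 4.00 | 15.8 |
| 8.00 | 14.7 |
| 20.0 | 14.7 |
| 50.0 | 14.8 |

alpha run (percent of the solid substrate charged)

| time / min | target / % |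
|---|---|
| 30.0 | 4.0 |
| 60.0 | 4.6 |
| 90.0 | 8.3 |
| 120 | 5.6 |

(readings scatter by 1 percentage point)

- as a solid, counted per litre of solution: solid substrate
- what is taken out of target is counted as made
- at the start none of the solid substrate is in solution
- additions bring no volume worth counting

- target, in percent of the solid substrate first charged, at 2.5 d
- which option adds most target ("none" when 2 percentage points or less is all one gets) (south / west / east / north-west / none)
- target present, with what was taken out counted in, in percent of the solid substrate first charged, after east
- target present, with what was taken out counted in, in percent of the solid substrate first charged, after north-west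

- south: change nothing and wait 5.0 d more
- west: at 2.5 d add partner, 50.0% of the amount charged, then wait 5.0 d
- east: at 2.5 d take out 90% of the target then present, then wait 5.0 d
- north-west: at 2.5 d raise the temperature by 25 K, then wait 5.0 d

I follow the readings from the start. At the first instant no solid substrate is in solution. In alpha, target reads 4.0% after 30.0 min, and the later readings up to 120 min average 6.17%. In eta, target already reads 15.8% at 4.00 h, and from 8.00 h to 50.0 h it averages 14.7%, with no drift beyond the scatter. That end level equals 8.19% of the partner charged, so the remaining partner is either still free or has been lost unseen.

Between the two averages I read 9.52%, and I call this the marginal yield on partner, the target gained per extra mole of partner charged. It is a reading across two temperatures and two lengths of run, and it carries the scatter of the readings. West adds 0.720 M of partner, so I expect it to add 8.6 percentage points. More partner pays on both views of the flat line, whereas east pays on one of them. If partner has been consumed, I expect target, with what is taken out counted in, to stay near 14.7% after east and after north-west. I therefore commit to west, and to that level for target now, after east and after north-west.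

The forecast, made from the same runs, takes the other view: “Nothing in it is being used up”. It gives 14.9% (14.2% to 15.7%) and chooses east, at about 12 points against 7.5 for west. After east it gives 27% (23.5% to 29.5%), and after north-west 20% (8% to 48%).

The flask gives 15.2% at 2.5 d, and the best option is west, with 16.6% after east and 15.1% after north-west.

    solid substrate ⇌ dissolved substrate, rate k1*(cs1 - [dissolved substrate]) while solid is left; crystals form when [dissolved substrate] > cs1 (solubility = 0.260 M, k = 0.00560 /s)
    dissolved substrate + partner → target (k = 6.10 × 10⁻⁴ /M/s, Ea = 60.0 kJ/mol)
    partner → side product A (k = 8.40 × 10⁻⁴ /s, Ea = 88.0 kJ/mol)
    solid substrate + target → side product B (k = 0.0100 /M/s, Ea = 69.0 kJ/mol)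
    2 solid substrate → self-condensation product (k = 0.00210 /M/s, Ea = 69.0 kJ/mol)
    target ⇌ isomer of the product (K = 0.110, k = 7.50 × 10⁻⁴ /s, Ea = 88.0 kJ/mol, ΔH = 3.00 kJ/mol)
    (constants at 20 °C)

The forecast and the flask part at east, which adds 1.4 points. At 6.00 h the asked flask holds partner at 0% and dissolved substrate at 25.6%: partner is its limiting reagent, though charged at 1.80 equivalents. West adds 8.6 points, against the 8.6 points reckoned from the marginal yield. On the neighbouring flask with 0.58 M of partner, the same yield taken down from 14.7% gives 4.50% of target. That flask gives 2.69%, with partner at 0% at 60.0 h.

The runs were generated by integration for an exercise.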